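All runs come from a simulation with made-up constants.

Amounts are what we have, so we divide the gain of bis adduct by the loss of solid substrate between two readings of one run. Time drops out.

| flask | solid substrate | reagent | remark | time |
|---|---|---|---|---|
| Monday's | 0.024 M | 0.025 M (fed, over 8.0 d) | run made earlier |  |
| Tuesday's | 0.024 M | 0.049 M (fed, over 8.0 d) | run made earlier |  |
| Sunday's | 0.024 M | 0.080 M (fed, over 8.0 d) | run made earlier |  |
| west | 0.024 M | 0.0960 M (fed, over 8.0 d) |  | 15 d |
| north | 0.024 M | 0.0288 M (fed, over 8.0 d) |  | 15 d |

| run | time / d | bis adduct / % | solid substrate / % |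
|---|---|---|---|
| Monday's | 0.625 | 0 | 61 |
| Monday's | 2.08 | 2 | 59 |
| Monday's | 4.00 | 4 | 51 |
| Monday's | 5.00 | 7 | 46 |
| Monday's | 8.00 | 12 | 29 |
| Tuesday's | 0.625 | 0 | 63 |
| Tuesday's | 1.04 | 1 | 59 |
| Tuesday's | 2.00 | 2 | 57 |
| Tuesday's | 4.00 | 7 | 42 |
| Tuesday's | 8.00 | 32 | 0 |
| Sunday's | 1.67 | 2 | 57 |
| Sunday's | 3.00 | 12 | 42 |
| Sunday's | 5.00 | 23 | 14 |
| Sunday's | 6.00 | 34 | 0 |
| Sunday's | 8.00 | 41 | 0 |

(readings scatter by 1.5 percentage points)

- given per volume of solution although it is solid: solid substrate
- what was read earlier has a scatter of 1.5 percentage points, one standard deviation
- at the start none of the solid substrate is in solution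

1. which of these holds the largest part of the solid substrate at the end of west (mono adduct / solid substrate / bis adduct / triple product)
2. which of these holds the largest part of the solid substrate at the end of north (mono adduct / solid substrate / bis adduct / triple product)
3. bis adduct at the end of west, in percent of the solid substrate charged

We count from the first readings, since Monday's solid already stands at 61% with 0% bis adduct. Sunday's run between 1.67 d and 5.00 d gives 0.488, and this quotient is the bis yield f. A second way, Tuesday's run from first reading to last, gives 0.508, so we trust about half, as a reading with scatter.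

Monday's run gives 0.375, and this one cheats. From first reading to last, Monday's run lost more solid substrate than its bis adduct accounts for at f, so we read the difference as waiting in mono adduct, 7.43% of the charge by our reckoning.

In north we take reagent as the limiting reagent. At 2 per bis adduct it carries 60.0% of the charge through, and f makes that 29.3% bis adduct in north, more than the 7.43% of mono adduct we read from Monday's run.

In west, bis adduct also goes on to triple product. Sunday's last 41% against a ceiling of f means 84.0% kept. We assume the loss goes as free reagent times days: 32.0 mM over 5.00 d in Sunday's run, 48.0 mM over 12.0 d in west. That exposure is 3.60 times Sunday's, so west keeps 53.3%. We commit to 26.0% bis adduct and 46.7% triple product, which is more.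

The forecast gives triple product for west, 27% bis adduct there, and mono adduct for north, “Reagent runs out, leaving mainly mono adduct”, where our reckoning differs.

West ends with 27.8% bis adduct and 53.0% triple product. North's largest is bis adduct, 27.9% against 8.86% mono adduct.

    starting material + reagent → mono adduct (k = 0.700 L mol⁻¹ h⁻¹)
    solid substrate ⇌ starting material, rate k2*(cs2 - [starting material]) while solid is left; crystals form when [starting material] > cs2 (solubility = 8.90 mM, k = 0.430 h⁻¹)
    reagent + bis adduct → triple product (k = 0.140 L mol⁻¹ h⁻¹)
    reagent + mono adduct → bis adduct (k = 2.90 L mol⁻¹ h⁻¹)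
    bis adduct ⇌ isomer of the product (K = 0.680, k = 0.190 h⁻¹)

Bis adduct and isomer of the product relax into one another with a half-life of 0.0615 d, short against 15 d, and west ends with 19.1% isomer. In west, f times what is not triple product gives 23.0%. In north, solid substrate and starting material together keep 40.2%, so f on the remainder gives 29.2%, and north holds 27.9%.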